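**Plan**
- The target is a 3',6''-linked biflavone: unit 1 is a 5-hydroxy-7-methoxyflavone, unit 2 a 5,7-dihydroxy-4'-methoxyflavone joined through its C6 to C3' of unit 1.
- Retrosynthesis first cuts the pyranone of unit 1 at O1–C2 and C2–C3 (cyclodehydration, Baker–Venkataraman), then the pyranone of unit 2 at C4–C4a and O1–C2 (Friedel–Crafts, O-vinylation).
- Ring B of unit 1 is a 1,3,4-trisubstituted benzene: C1' bears the carboxyl carbon, C3' ring A of unit 2, C4' the methoxy group. Cutting C1'–C2' and C5'–C6' gives a 2-methoxy-3-arylbuta-1,3-diene (C2', C3', C4', C5') and methyl propiolate (C1', C6').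
- Forward: bromophenol → aryl keto ester → diene; ring B by [4+2] and dehydrogenation, with the hindered biaryl bond carried in from the start; then the pyranone of unit 2, then the pyranone of unit 1, then debenzylation.
- Stereochemistry: there are no stereocentres, so nothing has to be set.

Key step: step 5

Assumption: the C3'–C6'' biaryl axis is taken as freely rotating. Compounds 14–16 are drawn as Z isomers; either alkene geometry should converge in step 9.

**Step 1**
Reactants: 1 3,5-bis(benzyloxy)phenol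
Product: 2 3,5-bis(benzyloxy)-4-bromophenol
Conditions: NBS (1.0 equiv), MeCN, −40 → 0 °C
Reagents that add atoms: N-bromosuccinimide, O=C1CCC(=O)N1Br
Why: Electrophilic aromatic bromination, in which the free hydroxyl is the strongest donor and a polar solvent at low temperature should direct bromine para to it, to C4 between the two benzyloxy groups, the same site that Vilsmeier formylation of 3,5-dialkoxyphenols favours.

**Step 2**
Reactants: 2 3,5-bis(benzyloxy)-4-bromophenol
Product: 3 [3,5-bis(benzyloxy)-4-bromophenoxy]triisopropylsilane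
Conditions: TIPSCl, imidazole, DMF, rt
Reagents that add atoms: triisopropylsilyl chloride, CC(C)[Si](Cl)(C(C)C)C(C)C
Why: Imidazole-promoted silylation of a phenol masks the oxygen that becomes O1 of unit 2 against n-BuLi, the titanium methylidene and DDQ, and the silyl ether is orthogonal to the benzyl ethers.

**Step 3**
Reactants: 3 [3,5-bis(benzyloxy)-4-bromophenoxy]triisopropylsilane; 4 dimethyl oxalate
Product: 6 methyl 2-[2,6-bis(benzyloxy)-4-(triisopropylsilyloxy)phenyl]-2-oxoacetate, via aryllithium 5 (not isolated)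
Conditions: n-BuLi, THF, −78 °C; cannulated into 4 (3 equiv), THF, −78 °C; aq. NH4Cl
Reagents that add atoms: none
Why: Bromine–lithium exchange at −78 °C is faster than benzylic deprotonation, and inverse addition of the hindered aryllithium to excess dialkyl oxalate should stop at the α-keto ester (aryl glyoxylate synthesis).

**Step 4**
Reactants: 6 methyl 2-[2,6-bis(benzyloxy)-4-(triisopropylsilyloxy)phenyl]-2-oxoacetate
Product: 8 2-[2,6-bis(benzyloxy)-4-(triisopropylsilyloxy)phenyl]-3-methoxybuta-1,3-diene, via acrylate 7 (not isolated)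
Conditions: Cp2TiMe2 (5 equiv), PhMe, 70 °C, dark; filtration through basic Al2O3
Reagents that add atoms: dimethyltitanocene Cp2TiMe2, C[Ti](C)(C1C=CC=C1)C1C=CC=C1
Why: Petasis methylenation, in which Cp2TiMe2 loses methane to give Cp2Ti=CH2 that converts C=O into C=CH2 through an oxatitanacyclobutane, first at the ketone (acrylate 7) and then at the conjugated ester, so the acid-sensitive methyl enol ether is made without acid, as in the known methylenation of unsaturated esters to 2-alkoxydienes.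

**Step 5**
Reactants: 8 2-[2,6-bis(benzyloxy)-4-(triisopropylsilyloxy)phenyl]-3-methoxybuta-1,3-diene; 9 methyl propiolate
Product: 11 methyl 3-[2,6-bis(benzyloxy)-4-(triisopropylsilyloxy)phenyl]-4-methoxybenzoate, via cyclohexa-1,4-diene adduct 10 (not isolated)
Conditions: 9 (3 equiv), cat. BHT, PhMe, 100 °C, sealed tube; evaporation of excess 9; then DDQ (1.1 equiv), PhMe, 0 °C → rt
Reagents that add atoms: none
Why: The electron-rich 2-methoxydiene and the electron-poor alkyne should combine in a concerted, asynchronous, normal-demand [4+2] cycloaddition in which the diene terminus next to the methoxy-bearing carbon bonds to the β-carbon of the propiolate, after which DDQ takes a hydride from a doubly allylic CH2 of adduct 10 and loss of a proton gives the arene. The closest known reaction type is the Diels–Alder addition of 2-alkoxy- or 2-silyloxybutadienes to propiolates followed by DDQ dehydrogenation. Ring B of unit 1 closes by intermolecular [4+2] cycloaddition, both ring bonds (C1'–C2' and C5'–C6') forming in one suprafacial event, and no stereocentre is created. The step needs regioselectivity (ester para to methoxy and meta to the aryl group), which the methoxy group secures as the dominant donor, because the aryl group is held perpendicular by its two ortho benzyloxy groups and cannot conjugate with the diene. The 2,3-disubstitution keeps the diene near the s-cis conformation, and the crowded biaryl bond is a spectator that is carried in, not formed. Benzyl and silyl ethers should tolerate one equivalent of DDQ at 0 °C, since the cyclohexadiene is by far the better hydride donor.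

**Step 6**
Reactants: 11 methyl 3-[2,6-bis(benzyloxy)-4-(triisopropylsilyloxy)phenyl]-4-methoxybenzoate
Product: 12 methyl 3-[2,6-bis(benzyloxy)-4-hydroxyphenyl]-4-methoxybenzoate
Conditions: Bu4NF, AcOH, THF, 0 °C → rt
Reagents that add atoms: none
Why: Fluoride-mediated cleavage of the aryl silyl ether, buffered with AcOH so that no free phenoxide attacks the ester, should leave the benzyl and methyl ethers untouched.

**Step 7**
Reactants: 12 methyl 3-[2,6-bis(benzyloxy)-4-hydroxyphenyl]-4-methoxybenzoate; 13 ethyl 3-(4-methoxyphenyl)prop-2-ynoate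
Product: 14 methyl 3-[2,6-bis(benzyloxy)-4-{[(Z)-3-ethoxy-1-(4-methoxyphenyl)-3-oxoprop-1-enyl]oxy}phenyl]-4-methoxybenzoate
Conditions: 13 (1.3 equiv), Cs2CO3 (0.3 equiv), DMF, 70 °C
Reagents that add atoms: none
Why: Base-catalysed oxa-Michael addition of the phenoxide to the aryl propiolate (first stage of the Ruhemann flavone synthesis) forms O1–C2 of unit 2 on the only free hydroxyl, which lies para to the biaryl bond, with anti addition favouring the Z adduct.

**Step 8**
Reactants: 14 methyl 3-[2,6-bis(benzyloxy)-4-{[(Z)-3-ethoxy-1-(4-methoxyphenyl)-3-oxoprop-1-enyl]oxy}phenyl]-4-methoxybenzoate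
Product: 15 3-[2,6-bis(benzyloxy)-4-{[(Z)-2-carboxy-1-(4-methoxyphenyl)ethenyl]oxy}phenyl]-4-methoxybenzoic acid
Conditions: LiOH·H2O (6 equiv), THF/H2O, 40 °C; then 1 M HCl
Reagents that add atoms: lithium hydroxide, [Li+].[OH-]
Why: Saponification of both esters at moderate temperature without an alcohol cosolvent (no alkoxide exchange at the β-aryloxy carbon) gives the diacid that serves both later acylations.

**Step 9**
Reactants: 15 3-[2,6-bis(benzyloxy)-4-{[(Z)-2-carboxy-1-(4-methoxyphenyl)ethenyl]oxy}phenyl]-4-methoxybenzoic acid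
Product: 18 3-[5,7-bis(benzyloxy)-2-(4-methoxyphenyl)-4-oxo-4H-chromen-6-yl]-4-methoxybenzoic acid, via bis(trifluoroacetic) mixed anhydride 16 (not isolated), via flavone mixed anhydride 17 (not isolated)
Conditions: (CF3CO)2O (5 equiv), CH2Cl2, 0 °C → rt; then H2O/THF, rt
Reagents that add atoms: none
Why: Intramolecular Friedel–Crafts acylation through the mixed trifluoroacetic anhydride closes the six-membered pyranone at the ring carbon ortho to the vinyloxy oxygen, which three oxygens activate (second stage of the Ruhemann synthesis), while acid-mediated E/Z equilibration supplies the reactive geometry and the aroyl mixed anhydride, lacking an intramolecular partner, is hydrolysed on work-up.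

**Step 10**
Reactants: 18 3-[5,7-bis(benzyloxy)-2-(4-methoxyphenyl)-4-oxo-4H-chromen-6-yl]-4-methoxybenzoic acid; 19 2',6'-dihydroxy-4'-methoxyacetophenone
Product: 20 2-acetyl-3-hydroxy-5-methoxyphenyl 3-[5,7-bis(benzyloxy)-2-(4-methoxyphenyl)-4-oxo-4H-chromen-6-yl]-4-methoxybenzoate
Conditions: DCC, cat. DMAP, CH2Cl2, 0 °C → rt (19 in twofold excess)
Reagents that add atoms: none
Why: Steglich esterification, in which an excess of the symmetrical dihydroxyacetophenone should ensure mono-aroylation because the second hydroxyl is tied up in the hydrogen bond to the acetyl group.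

**Step 11**
Reactants: 20 2-acetyl-3-hydroxy-5-methoxyphenyl 3-[5,7-bis(benzyloxy)-2-(4-methoxyphenyl)-4-oxo-4H-chromen-6-yl]-4-methoxybenzoate
Product: 21 1-{3-[5,7-bis(benzyloxy)-2-(4-methoxyphenyl)-4-oxo-4H-chromen-6-yl]-4-methoxyphenyl}-3-(2,6-dihydroxy-4-methoxyphenyl)propane-1,3-dione
Conditions: LiN(SiMe3)2 (3.5 equiv), THF, −78 → 0 °C; aq. NH4Cl
Reagents that add atoms: none
Why: Baker–Venkataraman rearrangement, in which the lithium enolate of the acetyl group attacks the neighbouring aroyl ester and the phenoxide leaves, forms C2–C3 of unit 1 under a non-nucleophilic base that should not open the flavone of unit 2.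

**Step 12**
Reactants: 21 1-{3-[5,7-bis(benzyloxy)-2-(4-methoxyphenyl)-4-oxo-4H-chromen-6-yl]-4-methoxyphenyl}-3-(2,6-dihydroxy-4-methoxyphenyl)propane-1,3-dione
Product: 22 5,7-bis(benzyloxy)-6-[5-(5-hydroxy-7-methoxy-4-oxo-4H-chromen-2-yl)-2-methoxyphenyl]-2-(4-methoxyphenyl)-4H-chromen-4-one
Conditions: p-TsOH·H2O (0.2 equiv), PhMe, 90 °C
Reagents that add atoms: none
Why: Acid-catalysed cyclodehydration of the o-hydroxyaryl 1,3-diketone (hemiketal, then loss of water) closes the pyranone of unit 1, and because the two hydroxyls are equivalent only the 5-hydroxy-7-methoxyflavone can form.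

**Step 13**
Reactants: 22 5,7-bis(benzyloxy)-6-[5-(5-hydroxy-7-methoxy-4-oxo-4H-chromen-2-yl)-2-methoxyphenyl]-2-(4-methoxyphenyl)-4H-chromen-4-one
Product: 23 5,7-dihydroxy-6-[5-(5-hydroxy-7-methoxy-4-oxo-4H-chromen-2-yl)-2-methoxyphenyl]-2-(4-methoxyphenyl)-4H-chromen-4-one
Conditions: H2 (1 atm), Pd/C (10 wt % Pd), THF/MeOH, rt
Reagents that add atoms: none
Why: Hydrogenolysis of the two benzyl ethers over palladium on carbon at atmospheric pressure should free the 5- and 7-hydroxyls of unit 2 without reducing the chromone double bonds or cleaving the methyl ethers.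

**Compound list**
1 | 3,5-bis(benzyloxy)phenol | Oc1cc(OCc2ccccc2)cc(OCc2ccccc2)c1 | starting material
2 | 3,5-bis(benzyloxy)-4-bromophenol | Oc1cc(OCc2ccccc2)c(Br)c(OCc2ccccc2)c1 | intermediate
3 | [3,5-bis(benzyloxy)-4-bromophenoxy]triisopropylsilane | CC(C)[Si](Oc1cc(OCc2ccccc2)c(Br)c(OCc2ccccc2)c1)(C(C)C)C(C)C | intermediate
4 | dimethyl oxalate | COC(=O)C(=O)OC | starting material
5 | [2,6-bis(benzyloxy)-4-(triisopropylsilyloxy)phenyl]lithium | [Li]c1c(OCc2ccccc2)cc(O[Si](C(C)C)(C(C)C)C(C)C)cc1OCc1ccccc1 | intermediate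
6 | methyl 2-[2,6-bis(benzyloxy)-4-(triisopropylsilyloxy)phenyl]-2-oxoacetate | COC(=O)C(=O)c1c(OCc2ccccc2)cc(O[Si](C(C)C)(C(C)C)C(C)C)cc1OCc1ccccc1 | intermediate
7 | methyl 2-[2,6-bis(benzyloxy)-4-(triisopropylsilyloxy)phenyl]prop-2-enoate | COC(=O)C(=C)c1c(OCc2ccccc2)cc(O[Si](C(C)C)(C(C)C)C(C)C)cc1OCc1ccccc1 | intermediate
8 | 2-[2,6-bis(benzyloxy)-4-(triisopropylsilyloxy)phenyl]-3-methoxybuta-1,3-diene | C=C(OC)C(=C)c1c(OCc2ccccc2)cc(O[Si](C(C)C)(C(C)C)C(C)C)cc1OCc1ccccc1 | intermediate
9 | methyl propiolate | C#CC(=O)OC | starting material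
10 | methyl 5-[2,6-bis(benzyloxy)-4-(triisopropylsilyloxy)phenyl]-4-methoxycyclohexa-1,4-diene-1-carboxylate | COC(=O)C1=CCC(OC)=C(c2c(OCc3ccccc3)cc(O[Si](C(C)C)(C(C)C)C(C)C)cc2OCc2ccccc2)C1 | intermediate
11 | methyl 3-[2,6-bis(benzyloxy)-4-(triisopropylsilyloxy)phenyl]-4-methoxybenzoate | COC(=O)c1ccc(OC)c(-c2c(OCc3ccccc3)cc(O[Si](C(C)C)(C(C)C)C(C)C)cc2OCc2ccccc2)c1 | intermediate
12 | methyl 3-[2,6-bis(benzyloxy)-4-hydroxyphenyl]-4-methoxybenzoate | COC(=O)c1ccc(OC)c(-c2c(OCc3ccccc3)cc(O)cc2OCc2ccccc2)c1 | intermediate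
13 | ethyl 3-(4-methoxyphenyl)prop-2-ynoate | CCOC(=O)C#Cc1ccc(OC)cc1 | starting material
14 | methyl 3-[2,6-bis(benzyloxy)-4-{[(Z)-3-ethoxy-1-(4-methoxyphenyl)-3-oxoprop-1-enyl]oxy}phenyl]-4-methoxybenzoate | CCOC(=O)/C=C(\Oc1cc(OCc2ccccc2)c(-c2cc(C(=O)OC)ccc2OC)c(OCc2ccccc2)c1)c1ccc(OC)cc1 | intermediate
15 | 3-[2,6-bis(benzyloxy)-4-{[(Z)-2-carboxy-1-(4-methoxyphenyl)ethenyl]oxy}phenyl]-4-methoxybenzoic acid | OC(=O)/C=C(\Oc1cc(OCc2ccccc2)c(-c2cc(C(=O)O)ccc2OC)c(OCc2ccccc2)c1)c1ccc(OC)cc1 | intermediate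
16 | bis(trifluoroacetic) mixed anhydride of diacid 15 | O=C(OC(=O)C(F)(F)F)/C=C(\Oc1cc(OCc2ccccc2)c(-c2cc(C(=O)OC(=O)C(F)(F)F)ccc2OC)c(OCc2ccccc2)c1)c1ccc(OC)cc1 | intermediate
17 | 3-[5,7-bis(benzyloxy)-2-(4-methoxyphenyl)-4-oxo-4H-chromen-6-yl]-4-methoxybenzoic trifluoroacetic anhydride | COc1ccc(-c2cc(=O)c3c(OCc4ccccc4)c(-c4cc(C(=O)OC(=O)C(F)(F)F)ccc4OC)c(OCc4ccccc4)cc3o2)cc1 | intermediate
18 | 3-[5,7-bis(benzyloxy)-2-(4-methoxyphenyl)-4-oxo-4H-chromen-6-yl]-4-methoxybenzoic acid | COc1ccc(-c2cc(=O)c3c(OCc4ccccc4)c(-c4cc(C(=O)O)ccc4OC)c(OCc4ccccc4)cc3o2)cc1 | intermediate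
19 | 2',6'-dihydroxy-4'-methoxyacetophenone | CC(=O)c1c(O)cc(OC)cc1O | starting material
20 | 2-acetyl-3-hydroxy-5-methoxyphenyl 3-[5,7-bis(benzyloxy)-2-(4-methoxyphenyl)-4-oxo-4H-chromen-6-yl]-4-methoxybenzoate | COc1ccc(-c2cc(=O)c3c(OCc4ccccc4)c(-c4cc(C(=O)Oc5cc(OC)cc(O)c5C(C)=O)ccc4OC)c(OCc4ccccc4)cc3o2)cc1 | intermediate
21 | 1-{3-[5,7-bis(benzyloxy)-2-(4-methoxyphenyl)-4-oxo-4H-chromen-6-yl]-4-methoxyphenyl}-3-(2,6-dihydroxy-4-methoxyphenyl)propane-1,3-dione | COc1ccc(-c2cc(=O)c3c(OCc4ccccc4)c(-c4cc(C(=O)CC(=O)c5c(O)cc(OC)cc5O)ccc4OC)c(OCc4ccccc4)cc3o2)cc1 | intermediate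
22 | 5,7-bis(benzyloxy)-6-[5-(5-hydroxy-7-methoxy-4-oxo-4H-chromen-2-yl)-2-methoxyphenyl]-2-(4-methoxyphenyl)-4H-chromen-4-one | COc1ccc(-c2cc(=O)c3c(OCc4ccccc4)c(-c4cc(-c5cc(=O)c6c(O)cc(OC)cc6o5)ccc4OC)c(OCc4ccccc4)cc3o2)cc1 | intermediate
23 | 5,7-dihydroxy-6-[5-(5-hydroxy-7-methoxy-4-oxo-4H-chromen-2-yl)-2-methoxyphenyl]-2-(4-methoxyphenyl)-4H-chromen-4-one (CNP0281098.0) | COc1ccc(-c2cc(=O)c3c(O)c(-c4cc(-c5cc(=O)c6c(O)cc(OC)cc6o5)ccc4OC)c(O)cc3o2)cc1 | target

**Count**
Total: 13 steps. Longest linear sequence: 13 steps (1 → 23); compounds 4, 9, 13 and 19 enter as purchased partners.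

**Steps most likely to fail**

Step 5 (key step). The cycloaddition on the crowded diene may be slow, so that thermal oligomerisation of the diene or of the propiolate, or hydrolysis of the enol ether by adventitious acid, outruns ring formation. The fallback keeps the [4+2] disconnection but uses an alkene dienophile. It sets out from diene 8, which is heated with methyl 2-chloroacrylate in PhMe at 80 °C. The CH2 carbon of this dienophile is its electrophilic end, so the orientation is unchanged, and the expected adduct is racemic methyl 1-chloro-3-[2,6-bis(benzyloxy)-4-(triisopropylsilyloxy)phenyl]-4-methoxycyclohex-3-ene-1-carboxylate F1. DBU then removes HCl to reach the cyclohexadiene 10, and DDQ aromatises it to benzoate 11, where the route is rejoined.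

Step 7. Conjugate addition to an alkyne deactivated by its p-anisyl group may be sluggish, and C-attack by the electron-rich phenoxide ring (leading toward a 4-arylcoumarin) or ester exchange may compete. The fallback sets out from phenol 12 and builds the pyranone by palladium-catalysed carbonylation instead. N-iodosuccinimide (MeCN, 0 °C) should iodinate ortho to the hydroxyl, the only open site of that ring, to give methyl 3-[2,6-bis(benzyloxy)-4-hydroxy-3-iodophenyl]-4-methoxybenzoate F2. Carbonylative Sonogashira coupling with 4-ethynylanisole under CO (1 atm) with PdCl2(PPh3)2 in Et2NH at 80 °C gives methyl 3-{2,6-bis(benzyloxy)-4-hydroxy-3-[3-(4-methoxyphenyl)prop-2-ynoyl]phenyl}-4-methoxybenzoate F3. Under the amine this ynone closes 6-endo to methyl 3-[5,7-bis(benzyloxy)-2-(4-methoxyphenyl)-4-oxo-4H-chromen-6-yl]-4-methoxybenzoate F4. Saponification with LiOH (THF/H2O) returns to the route at acid 18.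

Step 1. Bromination may occur ortho to the hydroxyl or twice, and a regioisomer carried forward would end in the 8-linked series. The fallback sets out from phenol 1 and marks the para position by formylation instead. Vilsmeier–Haack reaction (POCl3, DMF) should give 2,6-bis(benzyloxy)-4-hydroxybenzaldehyde F5, which separates easily from the chelated ortho isomer. Silylation (TIPSCl, imidazole) gives 2,6-bis(benzyloxy)-4-(triisopropylsilyloxy)benzaldehyde F6. 1-Methoxyvinyllithium F7, made from methyl vinyl ether and t-BuLi in THF at −78 → 0 °C, adds to F6 to give racemic 1-[2,6-bis(benzyloxy)-4-(triisopropylsilyloxy)phenyl]-2-methoxyprop-2-en-1-ol F8. Oxidation with MnO2 (CH2Cl2) gives 1-[2,6-bis(benzyloxy)-4-(triisopropylsilyloxy)phenyl]-2-methoxyprop-2-en-1-one F9. Methylenation of this ketone with Cp2TiMe2 (PhMe, 70 °C) returns to the route at diene 8.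

**Further compounds**
F1 | step 5 | methyl 1-chloro-3-[2,6-bis(benzyloxy)-4-(triisopropylsilyloxy)phenyl]-4-methoxycyclohex-3-ene-1-carboxylate (racemic) | COC(=O)C1(Cl)CCC(OC)=C(c2c(OCc3ccccc3)cc(O[Si](C(C)C)(C(C)C)C(C)C)cc2OCc2ccccc2)C1
F2 | step 7 | methyl 3-[2,6-bis(benzyloxy)-4-hydroxy-3-iodophenyl]-4-methoxybenzoate | COC(=O)c1ccc(OC)c(-c2c(OCc3ccccc3)cc(O)c(I)c2OCc2ccccc2)c1
F3 | step 7 | methyl 3-{2,6-bis(benzyloxy)-4-hydroxy-3-[3-(4-methoxyphenyl)prop-2-ynoyl]phenyl}-4-methoxybenzoate | COC(=O)c1ccc(OC)c(-c2c(OCc3ccccc3)cc(O)c(C(=O)C#Cc3ccc(OC)cc3)c2OCc2ccccc2)c1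
F4 | step 7 | methyl 3-[5,7-bis(benzyloxy)-2-(4-methoxyphenyl)-4-oxo-4H-chromen-6-yl]-4-methoxybenzoate | COc1ccc(-c2cc(=O)c3c(OCc4ccccc4)c(-c4cc(C(=O)OC)ccc4OC)c(OCc4ccccc4)cc3o2)cc1
F5 | step 1 | 2,6-bis(benzyloxy)-4-hydroxybenzaldehyde | O=Cc1c(OCc2ccccc2)cc(O)cc1OCc1ccccc1
F6 | step 1 | 2,6-bis(benzyloxy)-4-(triisopropylsilyloxy)benzaldehyde | O=Cc1c(OCc2ccccc2)cc(O[Si](C(C)C)(C(C)C)C(C)C)cc1OCc1ccccc1
F7 | step 1 | 1-methoxyvinyllithium | [Li]C(=C)OC
F8 | step 1 | 1-[2,6-bis(benzyloxy)-4-(triisopropylsilyloxy)phenyl]-2-methoxyprop-2-en-1-ol (racemic) | C=C(OC)C(O)c1c(OCc2ccccc2)cc(O[Si](C(C)C)(C(C)C)C(C)C)cc1OCc1ccccc1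
F9 | step 1 | 1-[2,6-bis(benzyloxy)-4-(triisopropylsilyloxy)phenyl]-2-methoxyprop-2-en-1-one | C=C(OC)C(=O)c1c(OCc2ccccc2)cc(O[Si](C(C)C)(C(C)C)C(C)C)cc1OCc1ccccc1
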